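**Plan**

- Flavanone numbering is used (O1, C2, C3, C4, C4a, C5–C8, C8a; ring A aromatic, ring C the pyranone, ring B the 2‑aryl group). The retrosynthesis first removes five O‑benzyl groups, then cuts O1–C8a and C4–C4a together, then the C2–C3 bond (aldol) and the side‑chain C=C (hydrogenation).
- Enabling feature: ring C is fused to ring A at the adjacent carbons C8a (bearing O1) and C4a (bearing the C4 carbonyl). These two carbons are the two termini of an aryne, and the C5 oxygen next to C4a polarises that aryne so that oxygen enters at C8a and the anion sits at C4a.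
- Forward order: the 1,1‑diarylethane side chain is built on a phloroacetophenone core, and ring A is then converted into an ortho‑silylaryl triflate. Separately the C2–C3 bond is made by aldol addition. Ring C closes in the aryne annulation, and hydrogenolysis ends the route.
- Stereochemistry: the side‑chain R centre comes from iridium‑catalysed asymmetric hydrogenation of a 1,1‑diarylethene. C2 (R) and C3 (R) come from a magnesium‑catalysed anti‑aldol under (S)‑4‑benzyloxazolidinone control. The annulation creates no stereocentre.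
- Design choices: the aldol hydroxyl enters the annulation as its O–SiMe3 ether, so the alkoxide is released without a proton. The annulation product carries five benzyl ethers (3‑O, 5‑O, 7‑O, 4'‑O and the side‑chain aryl O).

Key step: step 12

Assumption: the sense of induction is taken from the usual models — in step 9 the chelated Z‑enolate is attacked anti to the auxiliary benzyl group (giving 2R,3R); in step 4 the ligand antipode that gives R is fixed in a trial run and the other antipode is used if the sense is reversed.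

**Step 1**
Reactants: 1 2',4',6'-trihydroxyacetophenone
Product: 2 1-[2,6-dihydroxy-4-(methoxymethoxy)phenyl]ethanone
Conditions: MOMCl (1.0 equiv), i-Pr2NEt, THF, 0 °C
Reagents that add atoms: chloromethyl methyl ether, COCCl
Why: Williamson-type O-alkylation; the 4'-hydroxyl is the only one not hydrogen-bonded to the acetyl carbonyl and is the most acidic, so one equivalent of the chloride should etherify it preferentially, with any bis-ether removed by chromatography.

**Step 2**
Reactants: 2 1-[2,6-dihydroxy-4-(methoxymethoxy)phenyl]ethanone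
Product: 3 1-[2,6-bis(benzyloxy)-4-(methoxymethoxy)phenyl]ethanone
Conditions: BnBr (2.5 equiv), K2CO3, DMF, 70 °C
Reagents that add atoms: benzyl bromide, BrCc1ccccc1
Why: Williamson etherification of the two chelated ortho hydroxyls under forcing carbonate conditions, to which the MOM acetal is inert.

**Step 3**
Reactants: 3 1-[2,6-bis(benzyloxy)-4-(methoxymethoxy)phenyl]ethanone; 4 1-(benzyloxy)-4-bromobenzene
Product: 8 1,3-bis(benzyloxy)-2-{1-[4-(benzyloxy)phenyl]ethenyl}-5-(methoxymethoxy)benzene, via aryllithium 5 (not isolated), via arylcerium dichloride 6 (not isolated), via tertiary carbinol 7 (not isolated)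
Conditions: 4, n-BuLi, THF, −78 °C; CeCl3; then 3, −78 → 0 °C; then 1 M HCl, rt
Reagents that add atoms: none
Why: Bromine–lithium exchange, transmetalation to the weakly basic organocerium reagent (which suppresses enolisation of the hindered aryl methyl ketone) and 1,2-addition should give the doubly benzylic carbinol, which loses water by E1 dehydration on brief contact with dilute acid; only the methyl group carries β-hydrogens, so a single alkene can form.

**Step 4**
Reactants: 8 1,3-bis(benzyloxy)-2-{1-[4-(benzyloxy)phenyl]ethenyl}-5-(methoxymethoxy)benzene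
Product: 9 1,3-bis(benzyloxy)-2-{(1R)-1-[4-(benzyloxy)phenyl]ethyl}-5-(methoxymethoxy)benzene
Conditions: [Ir(cod)(tBu-PHOX)]BArF (2 mol %), H2 (5 bar), CH2Cl2, rt
Reagents that add atoms: none
Why: Iridium-catalysed asymmetric hydrogenation of a 1,1-diarylethene; the 2,6-dibenzyloxyaryl ring is forced perpendicular to the alkene while the 4-benzyloxyphenyl ring stays conjugated, so the chiral N,P-ligand pocket should tell the two aryl groups apart and deliver hydrogen to one enantioface, setting the R centre, while benzyl and MOM ethers are inert to this catalyst.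

**Step 5**
Reactants: 9 1,3-bis(benzyloxy)-2-{(1R)-1-[4-(benzyloxy)phenyl]ethyl}-5-(methoxymethoxy)benzene
Product: 10 3,5-bis(benzyloxy)-4-{(1R)-1-[4-(benzyloxy)phenyl]ethyl}phenol
Conditions: HCl (3 M in MeOH), THF, 40 °C
Reagents that add atoms: none
Why: Acid-catalysed acetal cleavage of the MOM ether; benzyl ethers are stable and the benzylic centre carries no ionisable leaving group, so its configuration should be kept.

**Step 6**
Reactants: 10 3,5-bis(benzyloxy)-4-{(1R)-1-[4-(benzyloxy)phenyl]ethyl}phenol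
Product: 11 3,5-bis(benzyloxy)-2-bromo-4-{(1R)-1-[4-(benzyloxy)phenyl]ethyl}phenol
Conditions: NBS (1.0 equiv), i-Pr2NH (10 mol %), CH2Cl2, −78 → −20 °C
Reagents that add atoms: N-bromosuccinimide, O=C1CCC(=O)N1Br
Why: Electrophilic aromatic bromination (amine-mediated ortho-bromination of a phenol); the two positions ortho to the hydroxyl are homotopic and the para position is blocked, so only one monobromide can form, and the phloroglucinol-type ring is far more reactive than the 4-benzyloxyphenyl ring.

**Step 7**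
Reactants: 11 3,5-bis(benzyloxy)-2-bromo-4-{(1R)-1-[4-(benzyloxy)phenyl]ethyl}phenol
Product: 14 3,5-bis(benzyloxy)-4-{(1R)-1-[4-(benzyloxy)phenyl]ethyl}-2-(trimethylsilyl)phenyl trifluoromethanesulfonate, via aryl trimethylsilyl ether 12 (not isolated), via lithium 2-silylphenoxide 13 (not isolated)
Conditions: HMDS, THF, 65 °C, then evaporation; n-BuLi, THF, −78 °C; then Tf2O, −78 °C → rt
Reagents that add atoms: hexamethyldisilazane, C[Si](C)(C)N[Si](C)(C)C; trifluoromethanesulfonic anhydride, O=S(=O)(OS(=O)(=O)C(F)(F)F)C(F)(F)F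
Why: O-silylation, bromine–lithium exchange with 1,3 O→C silyl shift (retro-Brook rearrangement) and O-sulfonylation of the resulting phenoxide form the standard sequence to ortho-silylaryl triflates; halogen–metal exchange at −78 °C is faster than any attack on the benzyl ethers.

**Step 8**
Reactants: 15 (4S)-4-benzyl-1,3-oxazolidin-2-one; 16 (benzyloxy)acetyl chloride
Product: 18 (4S)-4-benzyl-3-[(benzyloxy)acetyl]-1,3-oxazolidin-2-one, via N-lithio oxazolidinone 17 (not isolated)
Conditions: n-BuLi, THF, −78 °C; then 16, −78 → 0 °C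
Reagents that add atoms: none
Why: N-acylation of the lithiated oxazolidinone by the acid chloride, the standard way to load the auxiliary.

**Step 9**
Reactants: 18 (4S)-4-benzyl-3-[(benzyloxy)acetyl]-1,3-oxazolidin-2-one; 19 4-(benzyloxy)benzaldehyde
Product: 21 (4S)-4-benzyl-3-{(2R,3R)-2-(benzyloxy)-3-[4-(benzyloxy)phenyl]-3-hydroxypropanoyl}-1,3-oxazolidin-2-one, via O-trimethylsilyl aldol adduct 20 (not isolated)
Conditions: MgCl2 (20 mol %), Et3N, TMSCl, EtOAc, rt; then TFA, MeOH
Reagents that add atoms: none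
Why: Magnesium-halide-catalysed direct anti-aldol of an N-acyloxazolidinone with a non-enolisable aromatic aldehyde; the chelated Z-magnesium enolate should be attacked on the face away from the auxiliary benzyl group (C2 = R) through a boat-like transition state that places the aryl group anti (C3 = R), and silylation of the aldolate turns the catalyst over and blocks retro-aldol.

**Step 10**
Reactants: 21 (4S)-4-benzyl-3-{(2R,3R)-2-(benzyloxy)-3-[4-(benzyloxy)phenyl]-3-hydroxypropanoyl}-1,3-oxazolidin-2-one
Product: 22 methyl (2R,3R)-2-(benzyloxy)-3-[4-(benzyloxy)phenyl]-3-hydroxypropanoate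
Conditions: MeMgBr, MeOH, CH2Cl2, 0 °C
Reagents that add atoms: methanol, CO
Why: Magnesium methoxide transesterification at the exocyclic imide carbonyl; the chelated magnesium aldolate should resist retro-aldol and α-epimerisation, and the auxiliary is recovered.

**Step 11**
Reactants: 22 methyl (2R,3R)-2-(benzyloxy)-3-[4-(benzyloxy)phenyl]-3-hydroxypropanoate
Product: 23 methyl (2R,3R)-2-(benzyloxy)-3-[4-(benzyloxy)phenyl]-3-[(trimethylsilyl)oxy]propanoate
Conditions: TMSCl, imidazole, CH2Cl2, 0 °C
Reagents that add atoms: chlorotrimethylsilane, C[Si](C)(C)Cl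
Why: O-silylation of a secondary alcohol; the silyl ether replaces the hydroxyl proton by a fluoride-labile group so that the alkoxide can later be released under aprotic conditions.

**Step 12**
Reactants: 14 3,5-bis(benzyloxy)-4-{(1R)-1-[4-(benzyloxy)phenyl]ethyl}-2-(trimethylsilyl)phenyl trifluoromethanesulfonate; 23 methyl (2R,3R)-2-(benzyloxy)-3-[4-(benzyloxy)phenyl]-3-[(trimethylsilyl)oxy]propanoate
Product: 26 (2R,3R)-3,5,7-tris(benzyloxy)-2-[4-(benzyloxy)phenyl]-6-{(1R)-1-[4-(benzyloxy)phenyl]ethyl}-2,3-dihydro-4H-chromen-4-one, via tetrabutylammonium alkoxide 24 (not isolated), via 3-alkoxyaryne 25 (not isolated)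
Conditions: TBAT (1.1 equiv, added slowly), 23 (1.5 equiv), THF, 0 °C → rt
Reagents that add atoms: none
Why: Proposed new method: fluoride removes the aryl silyl group of 14, triflate leaves and aryne 25 forms, while fluoride (and later the expelled methoxide) cleaves the O–Si bond of 23 to give the proton-free alkoxide 24; this adds to the aryne carbon remote from the flanking benzyloxy group (future C8a), and the C4a aryl anion, stabilised inductively by that ortho oxygen, attacks the methyl ester and expels methoxide, so O1–C8a and C4–C4a form in one operation. The closest known reaction type is the fluoride-triggered annulation of arynes with ortho-hydroxy and ortho-amino benzoate esters to xanthones and acridones (heteroatom addition, then acylation of the aryl anion by the neighbouring ester); what is new is an aliphatic β-alkoxide that carries the ester on an sp3 chain. The pyranone closes by a 6-exo-trig acyl substitution. No stereocentre is created: C2 and C3 are carried in from 23 and the side-chain centre from 14, and the 2,3-trans arrangement is also the thermodynamically preferred one. The step needs regioselective addition to the unsymmetrical aryne, which the C5 benzyloxy group should secure by aryne distortion, inductive stabilisation of the anion and steric shielding of the nearer carbon. It also needs acylation to be faster than protonation, retro-aldol or α-deprotonation, which the silyl ether (no O–H proton), slow fluoride dosing (low standing alkoxide concentration), the aprotic solvent and silyl capture of methoxide as Me3SiOMe are meant to secure.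

**Step 13**
Reactants: 26 (2R,3R)-3,5,7-tris(benzyloxy)-2-[4-(benzyloxy)phenyl]-6-{(1R)-1-[4-(benzyloxy)phenyl]ethyl}-2,3-dihydro-4H-chromen-4-one
Product: 27 (2R,3R)-3,5,7-trihydroxy-2-(4-hydroxyphenyl)-6-[(1R)-1-(4-hydroxyphenyl)ethyl]-2,3-dihydro-4H-chromen-4-one
Conditions: H2 (1 atm), Pd(OH)2/C, EtOAc/MeOH, rt
Reagents that add atoms: none
Why: Catalytic hydrogenolysis of the five benzyl ethers; under mild neutral conditions the C2–O1 bond, the C4 ketone (hydrogen-bonded to the liberated 5-OH) and the diarylethane C–C bonds should survive, and no stereocentre is touched.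

**Compound list**

1 | 2',4',6'-trihydroxyacetophenone | CC(=O)c1c(O)cc(O)cc1O | starting material
2 | 1-[2,6-dihydroxy-4-(methoxymethoxy)phenyl]ethanone | CC(=O)c1c(O)cc(OCOC)cc1O | intermediate
3 | 1-[2,6-bis(benzyloxy)-4-(methoxymethoxy)phenyl]ethanone | CC(=O)c1c(OCc2ccccc2)cc(OCOC)cc1OCc1ccccc1 | intermediate
4 | 1-(benzyloxy)-4-bromobenzene | Brc1ccc(OCc2ccccc2)cc1 | starting material
5 | [4-(benzyloxy)phenyl]lithium | [Li]c1ccc(OCc2ccccc2)cc1 | intermediate
6 | [4-(benzyloxy)phenyl]cerium dichloride | Cl[Ce](Cl)c1ccc(OCc2ccccc2)cc1 | intermediate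
7 | 1-[2,6-bis(benzyloxy)-4-(methoxymethoxy)phenyl]-1-[4-(benzyloxy)phenyl]ethanol (racemic) | CC(O)(c1ccc(OCc2ccccc2)cc1)c1c(OCc2ccccc2)cc(OCOC)cc1OCc1ccccc1 | intermediate
8 | 1,3-bis(benzyloxy)-2-{1-[4-(benzyloxy)phenyl]ethenyl}-5-(methoxymethoxy)benzene | C=C(c1ccc(OCc2ccccc2)cc1)c1c(OCc2ccccc2)cc(OCOC)cc1OCc1ccccc1 | intermediate
9 | 1,3-bis(benzyloxy)-2-{(1R)-1-[4-(benzyloxy)phenyl]ethyl}-5-(methoxymethoxy)benzene | C[C@H](c1ccc(OCc2ccccc2)cc1)c1c(OCc2ccccc2)cc(OCOC)cc1OCc1ccccc1 | intermediate
10 | 3,5-bis(benzyloxy)-4-{(1R)-1-[4-(benzyloxy)phenyl]ethyl}phenol | C[C@H](c1ccc(OCc2ccccc2)cc1)c1c(OCc2ccccc2)cc(O)cc1OCc1ccccc1 | intermediate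
11 | 3,5-bis(benzyloxy)-2-bromo-4-{(1R)-1-[4-(benzyloxy)phenyl]ethyl}phenol | C[C@H](c1ccc(OCc2ccccc2)cc1)c1c(OCc2ccccc2)cc(O)c(Br)c1OCc1ccccc1 | intermediate
12 | [3,5-bis(benzyloxy)-2-bromo-4-{(1R)-1-[4-(benzyloxy)phenyl]ethyl}phenoxy]trimethylsilane | C[C@H](c1ccc(OCc2ccccc2)cc1)c1c(OCc2ccccc2)cc(O[Si](C)(C)C)c(Br)c1OCc1ccccc1 | intermediate
13 | lithium 3,5-bis(benzyloxy)-4-{(1R)-1-[4-(benzyloxy)phenyl]ethyl}-2-(trimethylsilyl)phenoxide | C[C@H](c1ccc(OCc2ccccc2)cc1)c1c(OCc2ccccc2)cc([O-])c([Si](C)(C)C)c1OCc1ccccc1.[Li+] | intermediate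
14 | 3,5-bis(benzyloxy)-4-{(1R)-1-[4-(benzyloxy)phenyl]ethyl}-2-(trimethylsilyl)phenyl trifluoromethanesulfonate | C[C@H](c1ccc(OCc2ccccc2)cc1)c1c(OCc2ccccc2)cc(OS(=O)(=O)C(F)(F)F)c([Si](C)(C)C)c1OCc1ccccc1 | intermediate
15 | (4S)-4-benzyl-1,3-oxazolidin-2-one | O=C1N[C@@H](Cc2ccccc2)CO1 | starting material
16 | (benzyloxy)acetyl chloride | O=C(Cl)COCc1ccccc1 | starting material
17 | lithium salt of (4S)-4-benzyl-1,3-oxazolidin-2-one (N-lithio) | [Li]N1[C@@H](Cc2ccccc2)COC1=O | intermediate
18 | (4S)-4-benzyl-3-[(benzyloxy)acetyl]-1,3-oxazolidin-2-one | O=C1OC[C@H](Cc2ccccc2)N1C(=O)COCc1ccccc1 | intermediate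
19 | 4-(benzyloxy)benzaldehyde | O=Cc1ccc(OCc2ccccc2)cc1 | starting material
20 | (4S)-4-benzyl-3-{(2R,3R)-2-(benzyloxy)-3-[4-(benzyloxy)phenyl]-3-[(trimethylsilyl)oxy]propanoyl}-1,3-oxazolidin-2-one | O=C1OC[C@H](Cc2ccccc2)N1C(=O)[C@H](OCc1ccccc1)[C@@H](c1ccc(OCc2ccccc2)cc1)O[Si](C)(C)C | intermediate
21 | (4S)-4-benzyl-3-{(2R,3R)-2-(benzyloxy)-3-[4-(benzyloxy)phenyl]-3-hydroxypropanoyl}-1,3-oxazolidin-2-one | O=C1OC[C@H](Cc2ccccc2)N1C(=O)[C@H](OCc1ccccc1)[C@@H](c1ccc(OCc2ccccc2)cc1)O | intermediate
22 | methyl (2R,3R)-2-(benzyloxy)-3-[4-(benzyloxy)phenyl]-3-hydroxypropanoate | COC(=O)[C@H](OCc1ccccc1)[C@@H](c1ccc(OCc2ccccc2)cc1)O | intermediate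
23 | methyl (2R,3R)-2-(benzyloxy)-3-[4-(benzyloxy)phenyl]-3-[(trimethylsilyl)oxy]propanoate | COC(=O)[C@H](OCc1ccccc1)[C@@H](c1ccc(OCc2ccccc2)cc1)O[Si](C)(C)C | intermediate
24 | tetrabutylammonium (1R,2R)-2-(benzyloxy)-1-[4-(benzyloxy)phenyl]-3-methoxy-3-oxopropan-1-olate | COC(=O)[C@H](OCc1ccccc1)[C@@H](c1ccc(OCc2ccccc2)cc1)[O-].CCCC[N+](CCCC)(CCCC)CCCC | intermediate
25 | 1,3-bis(benzyloxy)-2-{(1R)-1-[4-(benzyloxy)phenyl]ethyl}-4,5-didehydrobenzene (aryne) | C[C@H](c1ccc(OCc2ccccc2)cc1)C1=C(OCc2ccccc2)C#CC=C1OCc1ccccc1 | intermediate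
26 | (2R,3R)-3,5,7-tris(benzyloxy)-2-[4-(benzyloxy)phenyl]-6-{(1R)-1-[4-(benzyloxy)phenyl]ethyl}-2,3-dihydro-4H-chromen-4-one | C[C@H](c1ccc(OCc2ccccc2)cc1)c1c(OCc2ccccc2)cc2c(c1OCc1ccccc1)C(=O)[C@H](OCc1ccccc1)[C@@H](c1ccc(OCc3ccccc3)cc1)O2 | intermediate
27 | (2R,3R)-3,5,7-trihydroxy-2-(4-hydroxyphenyl)-6-[(1R)-1-(4-hydroxyphenyl)ethyl]-2,3-dihydro-4H-chromen-4-one (CNP0379731.1) | C[C@H](c1ccc(O)cc1)c1c(O)cc2c(c1O)C(=O)[C@H](O)[C@@H](c1ccc(O)cc1)O2 | target

**Step count and risks**

Total step count: 13. Longest linear sequence: 9 steps (steps 1–7, 12, 13); steps 8–11 form the second branch.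

Steps most likely to fail:

1. Step 12 (the proposed new method). The C4a aryl anion may be protonated (by adventitious water or by the α-C–H of the ester) before it reaches the ester. The free alkoxide may fragment by retro-aldol or eliminate. The product may ring-open or epimerise at C3 if base accumulates. The fallback uses known chemistry and makes the two bonds in separate operations. It sets out from 14 and the free hydroxy ester 22. With CsF in MeCN at rt, the ordinary O–H insertion of the aryne should give methyl (2R,3R)-2-(benzyloxy)-3-[4-(benzyloxy)phenyl]-3-(3,5-bis(benzyloxy)-4-{(1R)-1-[4-(benzyloxy)phenyl]ethyl}phenoxy)propanoate F1, the same aryl ether that premature protonation would produce. Its aryloxy ring is symmetric about the O–C1/C4 axis, so both positions ortho to the ether oxygen are equivalent. Mild ester hydrolysis (LiOH, THF/H2O, 0 °C) should give the corresponding propanoic acid F2. Intramolecular Friedel–Crafts acylation of this 3-aryloxypropanoic acid onto the strongly activated ring (TFAA, CH2Cl2, 0 °C) should then close C4–C4a and return to the route at 26.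

2. Step 4. The catalyst may discriminate poorly between the alkene enantiofaces, or the Brønsted-acidic iridium hydride may reduce the electron-rich alkene through an ionic, non-selective pathway. The fallback replaces asymmetric catalysis by resolution and sets out from 8. Hydrogenation with achiral [Ir(cod)(PCy3)(py)]PF6 should give racemic 1,3-bis(benzyloxy)-2-{1-[4-(benzyloxy)phenyl]ethyl}-5-(methoxymethoxy)benzene F3. Acidic MOM cleavage as in step 5 should give racemic 3,5-bis(benzyloxy)-4-{1-[4-(benzyloxy)phenyl]ethyl}phenol F4. Preparative chiral SFC should separate this into 10, where the route is rejoined, and the unwanted (S)-3,5-bis(benzyloxy)-4-{1-[4-(benzyloxy)phenyl]ethyl}phenol F5.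

3. Step 9. The α-benzyloxy oxygen may change the chelation pattern of the magnesium enolate and erode anti/syn and facial selectivity, and the electron-rich aldehyde may add slowly. The fallback replaces auxiliary control by reagent control and sets out from 16 and 19. Acylation of ethanethiol with 16 (Et3N, CH2Cl2) should give S-ethyl 2-(benzyloxy)ethanethioate F6. Enolisation and silylation (LDA, TMSCl, THF, −78 °C) should give (Z)-2-(benzyloxy)-1-(ethylsulfanyl)-1-[(trimethylsilyl)oxy]ethene F7. A Mukaiyama aldol with 19, promoted by tin(II) triflate, a proline-derived chiral diamine (antipode chosen for the 2R,3R series) and Bu2Sn(OAc)2 in CH2Cl2 at −78 °C, is anti-selective for α-benzyloxy thioester enolates. It should give S-ethyl (2R,3R)-2-(benzyloxy)-3-[4-(benzyloxy)phenyl]-3-hydroxypropanethioate F8. Silver(I)-assisted methanolysis (AgOCOCF3, MeOH) returns to the route at 22.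

**Further compounds**

F1 | step 12 | methyl (2R,3R)-2-(benzyloxy)-3-[4-(benzyloxy)phenyl]-3-(3,5-bis(benzyloxy)-4-{(1R)-1-[4-(benzyloxy)phenyl]ethyl}phenoxy)propanoate | COC(=O)[C@H](OCc1ccccc1)[C@@H](c1ccc(OCc2ccccc2)cc1)Oc1cc(OCc2ccccc2)c([C@H](C)c2ccc(OCc3ccccc3)cc2)c(OCc2ccccc2)c1
F2 | step 12 | (2R,3R)-2-(benzyloxy)-3-[4-(benzyloxy)phenyl]-3-(3,5-bis(benzyloxy)-4-{(1R)-1-[4-(benzyloxy)phenyl]ethyl}phenoxy)propanoic acid | OC(=O)[C@H](OCc1ccccc1)[C@@H](c1ccc(OCc2ccccc2)cc1)Oc1cc(OCc2ccccc2)c([C@H](C)c2ccc(OCc3ccccc3)cc2)c(OCc2ccccc2)c1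
F3 | step 4 | racemic 1,3-bis(benzyloxy)-2-{1-[4-(benzyloxy)phenyl]ethyl}-5-(methoxymethoxy)benzene | CC(c1ccc(OCc2ccccc2)cc1)c1c(OCc2ccccc2)cc(OCOC)cc1OCc1ccccc1
F4 | step 4 | racemic 3,5-bis(benzyloxy)-4-{1-[4-(benzyloxy)phenyl]ethyl}phenol | CC(c1ccc(OCc2ccccc2)cc1)c1c(OCc2ccccc2)cc(O)cc1OCc1ccccc1
F5 | step 4 | 3,5-bis(benzyloxy)-4-{(1S)-1-[4-(benzyloxy)phenyl]ethyl}phenol | C[C@@H](c1ccc(OCc2ccccc2)cc1)c1c(OCc2ccccc2)cc(O)cc1OCc1ccccc1
F6 | step 9 | S-ethyl 2-(benzyloxy)ethanethioate | CCSC(=O)COCc1ccccc1
F7 | step 9 | (Z)-2-(benzyloxy)-1-(ethylsulfanyl)-1-[(trimethylsilyl)oxy]ethene | CCS/C(O[Si](C)(C)C)=C\OCc1ccccc1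
F8 | step 9 | S-ethyl (2R,3R)-2-(benzyloxy)-3-[4-(benzyloxy)phenyl]-3-hydroxypropanethioate | CCSC(=O)[C@H](OCc1ccccc1)[C@@H](c1ccc(OCc2ccccc2)cc1)O
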